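**Retrosynthetic overview**

1. Numbering used: ring A (cyclopentane) is C1 (ring-fusion C–CH3), C2, C3, C4 (C(OH)i-Pr), C5 (ring-fusion CH); ring B (cycloheptene) continues with C6 (CH–O-acyl), C7=C8(CH3), C9 (CH–OH), C10 (CH2).
2. End game: target ⇐ phenol deacetylation ⇐ Luche reduction at C9 ⇐ acylation of O6 ⇐ hydroxy enone (ring B closed, C9 as ketone).
3. Key disconnection C8–C9: hydroxy enone ⇐ iodoalkenyl δ-lactone, in which O6 carries C9 as its acyl group (temporary ring C6–O6–C9–C10–C1–C5); iodine–lithium exchange at C8 and 1,4 O→C acyl transfer close ring B and open the lactone in one operation.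
4. Enabling feature: the cis-ene-1,4-dioxygen unit O6–C6–C7=C8–C9–O of ring B, which lets O6 and C9 be tied as a lactone so that the Z-alkenyl carbon C8 lies 1,3-diaxial to the C9 carbonyl.
5. δ-Lactone ⇐ iodoalkenyl diol ⇐ three-component assembly on purchased ring A: 3-methylcyclopent-2-enone + α-silylvinyl alane (C9–C10) + (Z)-3-iodobut-2-enal (C6–C8), then i-Pr at C4; ring order: ring A (bought), temporary lactone, ring B.

Key step: step 8

Remark: 4-acetoxy-3-methoxybenzoic acid is treated as a purchased compound, and the chiral carbene ligand of step 1 is used in the enantiomeric form that gives the S product.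

**Step 1**
Reactants: 1 3-methylcyclopent-2-en-1-one; 2 ethynyltrimethylsilane
Product: 5 trimethyl({(3S)-3-methyl-3-[1-(trimethylsilyl)ethenyl]cyclopent-1-en-1-yl}oxy)silane, via alkenylalane 3 (not isolated), via aluminium enolate 4 (not isolated)
Conditions: 2, i-Bu2AlH, hexane/THF, 55 °C; then 1, Cu(OTf)2 (5 mol %), Ag2L2 (L = chiral sulfonate-bearing N-heterocyclic carbene, 2.5 mol %), THF, −30 → 0 °C; then Me3SiOTf, −78 → 0 °C
Reagents that add atoms: trimethylsilyl trifluoromethanesulfonate, C[Si](C)(C)OS(=O)(=O)C(F)(F)F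
Why: Copper-catalysed asymmetric conjugate addition of the α-silyl alkenylalane (from α-selective hydroalumination of 2) to the β-methyl enone should set the quaternary centre C1 under control of the chiral carbene–copper catalyst, and O-silylation of the regiodefined aluminium enolate fixes enolisation towards C5.

**Step 2**
Reactants: 6 but-2-yn-1-ol
Product: 8 (Z)-3-iodobut-2-en-1-ol, via cyclic alkenylalanate 7 (not isolated)
Conditions: NaAlH2(OCH2CH2OMe)2, THF, 0 °C → rt; EtOAc; then I2, THF, −78 → 0 °C
Reagents that add atoms: iodine, II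
Why: Hydroxyl-directed trans-hydroalumination of the propargylic alcohol followed by iodinolysis of the C–Al bond with retention should give the Z-iodoalkene regio- and stereospecifically.

**Step 3**
Reactants: 8 (Z)-3-iodobut-2-en-1-ol
Product: 9 (Z)-3-iodobut-2-enal
Conditions: MnO2, CH2Cl2, rt, dark
Reagents that add atoms: none
Why: MnO2 oxidation of an allylic alcohol under neutral conditions should give the enal without loss of the Z geometry.

**Step 4**
Reactants: 5 silyl enol ether; 9 (Z)-3-iodobut-2-enal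
Product: 11 (2S,3S)-2-[(1R,2Z)-1-hydroxy-3-iodobut-2-en-1-yl]-3-methyl-3-[1-(trimethylsilyl)ethenyl]cyclopentan-1-one, via lithium enolate 10 (not isolated)
Conditions: MeLi, THF, 0 °C; then 9, −78 °C; AcOH, −78 °C
Reagents that add atoms: none
Why: Cleavage of the enol silane by MeLi gives the regiodefined lithium enolate, whose aldol addition through a Zimmerman–Traxler transition state (cyclic E-enolate) should give the anti C5/C6 relationship, the aldehyde attacking C5 on the face opposite the bulky 1-(trimethylsilyl)ethenyl group of C1 (cis to the methyl group).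

**Step 5**
Reactants: 11 aldol
Product: 12 (1R,2S,3S)-2-[(1R,2Z)-1-hydroxy-3-iodobut-2-en-1-yl]-3-methyl-1-(propan-2-yl)-3-[1-(trimethylsilyl)ethenyl]cyclopentan-1-ol
Conditions: i-PrMgCl, CeCl3, THF, −78 °C (premixed 1 h); then 11, −78 → −40 °C; aq. AcOH
Reagents that add atoms: isopropylmagnesium chloride, CC(C)[Mg]Cl
Why: Organocerium 1,2-addition suppresses enolisation, reduction and retro-aldol of the hindered β-hydroxy ketone, and attack on C4 trans to the adjacent C5 side chain should give the tertiary alcohol with OH cis to that chain.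

**Step 6**
Reactants: 12 diol
Product: 14 (1R,2S,3S)-3-[2-hydroxy-1-(trimethylsilyl)ethyl]-2-[(1R,2Z)-1-hydroxy-3-iodobut-2-en-1-yl]-3-methyl-1-(propan-2-yl)cyclopentan-1-ol (both epimers at the silyl-bearing carbon), via B-alkyl borane 13 (not isolated)
Conditions: 9-BBN-H (excess), THF, 60 °C; then NaOH, H2O2, 0 °C → rt
Reagents that add atoms: hydrogen peroxide, OO
Why: Anti-Markovnikov hydroboration–oxidation with 9-BBN places boron on the terminal carbon of the 1,1-disubstituted vinylsilane while the trisubstituted iodoalkene is inert, and the new silyl-bearing centre is of no consequence because it is lost in step 7.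

**Step 7**
Reactants: 14 triol
Product: 16 (1R,4aR,7R,7aS)-7-hydroxy-1-[(1Z)-2-iodoprop-1-en-1-yl]-4a-methyl-7-(propan-2-yl)hexahydrocyclopenta[c]pyran-3(1H)-one, via alpha-silyl lactone 15 (not isolated)
Conditions: PhI(OAc)2, TEMPO (cat.), CH2Cl2, rt; then Bu4NF/AcOH (1:1), THF, 0 °C
Reagents that add atoms: none
Why: TEMPO/PhI(OAc)2 oxidative lactonisation of the 1,5-diol (primary alcohol to aldehyde, lactol, lactone) is selective for the primary hydroxyl over the hindered secondary and tertiary ones, and fluoride then protodesilylates the α-silyl carbonyl compound without touching a stereocentre of 16.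

**Step 8**
Reactants: 16 iodoalkenyl δ-lactone
Product: 19 (3R,3aS,4S,8aR)-3,4-dihydroxy-6,8a-dimethyl-3-(propan-2-yl)-2,3,3a,4,8,8a-hexahydroazulen-7(1H)-one, via alkenyllithium alkoxide 17 (not isolated), via bridged lithium hemiketalate 18 (not isolated)
Conditions: t-BuLi (3.2 equiv), THF/Et2O/pentane, −100 → −78 °C; AcOH, −78 °C → rt
Reagents that add atoms: none
Why: t-BuLi deprotonates the tertiary hydroxyl and then exchanges iodine for lithium at C8 with retention of the Z geometry; the alkenyllithium 17 adds to the lactone carbonyl C9 to give the oxygen-bridged hemiketalate 18, whose C9–O6 bond opens on quench, so that the acyl carbon is transferred from O6 to C8 (1,4 O→C) and the δ-lactone is exchanged for the cycloheptenone. The closest known reaction type is the Parham cyclisation (halogen–lithium exchange followed by intramolecular acylation of an aryl- or alkenyllithium by an ester, amide or lactone, stopping at the tetrahedral stage), here in the topology of an anionic homo-Fries shift. The new bond closes ring B in a 7-exo-trig mode and, transiently, the 2,5-dihydrofuran ring O6–C6–C7–C8–C9 in a 5-exo-trig mode; the temporary ring through O6 is cleaved in the same operation. No stereocentre remains to be set in 19 (the hemiketal carbon of 18 is fixed by the bridge), C1, C4, C5 and C6 are not touched, and the cis arrangement of C6 and C9 on C7=C8 that ring B demands is that of the Z-iodide. The step needs exchange to outrun addition of t-BuLi to the lactone and needs a single addition: the first is secured by the rate of iodine–lithium exchange at −100 °C, the second by the persistence of the hemiketalate until the acid quench. Reach is secured by the substrate, because the trans-fused lactone carries the alkenyl group axial on C6 and therefore 1,3-diaxial to the C9 carbonyl.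

**Step 9**
Reactants: 19 hydroxy enone; 20 4-acetoxy-3-methoxybenzoic acid
Product: 21 (3R,3aS,4S,8aR)-3-hydroxy-6,8a-dimethyl-7-oxo-3-(propan-2-yl)-1,2,3,3a,4,7,8,8a-octahydroazulen-4-yl 4-acetoxy-3-methoxybenzoate
Conditions: EDC·HCl, DMAP, CH2Cl2, rt
Reagents that add atoms: none
Why: Steglich esterification can only acylate the secondary C6 hydroxyl, because C9 is at the ketone level and the C4 hydroxyl is tertiary.

**Step 10**
Reactants: 21 ester enone
Product: 22 (3R,3aS,4S,7R,8aR)-3,7-dihydroxy-6,8a-dimethyl-3-(propan-2-yl)-1,2,3,3a,4,7,8,8a-octahydroazulen-4-yl 4-acetoxy-3-methoxybenzoate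
Conditions: NaBH4, CeCl3·7H2O, MeOH, −78 °C
Reagents that add atoms: none
Why: Luche 1,2-reduction of the enone should deliver hydride to C9 on the face opposite the pseudo-axial angular methyl group on C1 (1,3 to C9), which leaves the new hydroxyl cis to that methyl group and so gives the 7R allylic alcohol.

**Step 11**
Reactants: 22 acetyl-protected target
Product: 23 (3R,3aS,4S,7R,8aR)-3,7-dihydroxy-6,8a-dimethyl-3-(propan-2-yl)-1,2,3,3a,4,7,8,8a-octahydroazulen-4-yl 4-hydroxy-3-methoxybenzoate (target)
Conditions: K2CO3 (cat.), MeOH, 0 °C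
Reagents that add atoms: none
Why: Base-catalysed methanolysis (transesterification) cleaves the aryl acetate far faster than the hindered alkyl benzoate and releases the phenol.

**Compound list**

1 | 3-methylcyclopent-2-en-1-one | CC1=CC(=O)CC1 | starting material
2 | ethynyltrimethylsilane | C#C[Si](C)(C)C | starting material
3 | bis(2-methylpropyl)[1-(trimethylsilyl)ethenyl]alane | C=C([Si](C)(C)C)[Al](CC(C)C)CC(C)C | intermediate
4 | diisobutylaluminium enolate of (S)-3-methyl-3-[1-(trimethylsilyl)ethenyl]cyclopentanone (enolised towards C5) | CC(C)C[Al](CC(C)C)OC1=C[C@@](C)(C(=C)[Si](C)(C)C)CC1 | intermediate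
5 | trimethyl({(3S)-3-methyl-3-[1-(trimethylsilyl)ethenyl]cyclopent-1-en-1-yl}oxy)silane | C[Si](C)(C)OC1=C[C@@](C)(C(=C)[Si](C)(C)C)CC1 | intermediate
6 | but-2-yn-1-ol | CC#CCO | starting material
7 | sodium cyclic (Z)-alkenylalanate (five-membered O–Al–C=C–C ring, two 2-methoxyethoxy ligands) | CC1=CCO[Al-]1(OCCOC)OCCOC.[Na+] | intermediate
8 | (Z)-3-iodobut-2-en-1-ol | C/C(I)=C/CO | intermediate
9 | (Z)-3-iodobut-2-enal | C/C(I)=C/C=O | intermediate
10 | lithium enolate corresponding to 5 | [Li]OC1=C[C@@](C)(C(=C)[Si](C)(C)C)CC1 | intermediate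
11 | (2S,3S)-2-[(1R,2Z)-1-hydroxy-3-iodobut-2-en-1-yl]-3-methyl-3-[1-(trimethylsilyl)ethenyl]cyclopentan-1-one (anti aldol, side chain cis to CH3) | C/C(I)=C/[C@H](O)[C@H]1C(=O)CC[C@]1(C)C(=C)[Si](C)(C)C | intermediate
12 | (1R,2S,3S)-2-[(1R,2Z)-1-hydroxy-3-iodobut-2-en-1-yl]-3-methyl-1-(propan-2-yl)-3-[1-(trimethylsilyl)ethenyl]cyclopentan-1-ol | C/C(I)=C/[C@H](O)[C@H]1[C@](O)(C(C)C)CC[C@]1(C)C(=C)[Si](C)(C)C | intermediate
13 | B-alkyl-9-borabicyclo[3.3.1]nonane adduct of 12 (boron on the terminal carbon, silyl-bearing carbon unassigned) | C/C(I)=C/[C@H](O)[C@H]1[C@](O)(C(C)C)CC[C@]1(C)C(CB2C3CCCC2CCC3)[Si](C)(C)C | intermediate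
14 | (1R,2S,3S)-3-[2-hydroxy-1-(trimethylsilyl)ethyl]-2-[(1R,2Z)-1-hydroxy-3-iodobut-2-en-1-yl]-3-methyl-1-(propan-2-yl)cyclopentan-1-ol (both epimers at the silyl-bearing carbon) | C/C(I)=C/[C@H](O)[C@H]1[C@](O)(C(C)C)CC[C@]1(C)C(CO)[Si](C)(C)C | intermediate
15 | 4-(trimethylsilyl) derivative of lactone 16 (silyl-bearing carbon unassigned) | C/C(I)=C/[C@@H]1OC(=O)C([Si](C)(C)C)[C@@]2(C)CC[C@@](O)(C(C)C)[C@H]12 | intermediate
16 | (1R,4aR,7R,7aS)-7-hydroxy-1-[(1Z)-2-iodoprop-1-en-1-yl]-4a-methyl-7-(propan-2-yl)hexahydrocyclopenta[c]pyran-3(1H)-one (trans-fused δ-lactone) | C/C(I)=C/[C@@H]1OC(=O)C[C@@]2(C)CC[C@@](O)(C(C)C)[C@H]12 | intermediate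
17 | lithium alkoxide of 16 with lithium in place of iodine (Z-alkenyllithium) | C/C([Li])=C/[C@@H]1OC(=O)C[C@@]2(C)CC[C@@](O[Li])(C(C)C)[C@H]12 | intermediate
18 | dilithium salt of the bridged hemiketal (O6 bridging C6 and C9 of ring B, 8-oxabicyclo[3.2.1]oct-6-ene core fused to ring A) | O1[C@H]2C=C(C)[C@]1(O[Li])C[C@@]3(C)CC[C@@](O[Li])(C(C)C)[C@H]23 | intermediate
19 | (3R,3aS,4S,8aR)-3,4-dihydroxy-6,8a-dimethyl-3-(propan-2-yl)-2,3,3a,4,8,8a-hexahydroazulen-7(1H)-one | O[C@H]1C=C(C)C(=O)C[C@@]2(C)CC[C@@](O)(C(C)C)[C@H]12 | intermediate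
20 | 4-acetoxy-3-methoxybenzoic acid | COc1cc(C(=O)O)ccc1OC(C)=O | starting material
21 | (3R,3aS,4S,8aR)-3-hydroxy-6,8a-dimethyl-7-oxo-3-(propan-2-yl)-1,2,3,3a,4,7,8,8a-octahydroazulen-4-yl 4-acetoxy-3-methoxybenzoate | COc1cc(C(=O)O[C@H]2C=C(C)C(=O)C[C@@]3(C)CC[C@@](O)(C(C)C)[C@H]23)ccc1OC(C)=O | intermediate
22 | (3R,3aS,4S,7R,8aR)-3,7-dihydroxy-6,8a-dimethyl-3-(propan-2-yl)-1,2,3,3a,4,7,8,8a-octahydroazulen-4-yl 4-acetoxy-3-methoxybenzoate | COc1cc(C(=O)O[C@H]2C=C(C)[C@H](O)C[C@@]3(C)CC[C@@](O)(C(C)C)[C@H]23)ccc1OC(C)=O | intermediate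
23 | (3R,3aS,4S,7R,8aR)-3,7-dihydroxy-6,8a-dimethyl-3-(propan-2-yl)-1,2,3,3a,4,7,8,8a-octahydroazulen-4-yl 4-hydroxy-3-methoxybenzoate | COc1cc(C(=O)O[C@H]2C=C(C)[C@H](O)C[C@@]3(C)CC[C@@](O)(C(C)C)[C@H]23)ccc1O | target

**Step count**

Total step count: 11. Longest linear sequence: 10 steps (steps 2, 3, 4, 5, 6, 7, 8, 9, 10, 11, from but-2-yn-1-ol 6 to the target); step 1 is a one-step branch that joins this sequence at step 4.

**Steps most likely to fail**

Step 8. t-BuLi may add to the lactone carbonyl, or the alkenyllithium may be protonated before it reaches C9, because the 1,3-diaxial approach passes under the angular methyl group and leads to a strained bridged intermediate. The fallback sets out from lactone 16 and comes back at hydroxy enone 19. Aminolysis of 16 with the aluminium amide made from Me3Al and MeNH(OMe)·HCl (CH2Cl2, 0 °C → rt) opens the lactone to the hydroxy Weinreb amide 2-[(1R,2S,3R)-3-hydroxy-2-[(1R,2Z)-1-hydroxy-3-iodobut-2-en-1-yl]-1-methyl-3-(propan-2-yl)cyclopentyl]-N-methoxy-N-methylacetamide F1. t-BuLi (4.2 equiv, −100 → −78 °C) then deprotonates both hydroxyls, exchanges iodine for lithium and closes ring B by 7-exo-trig acylation on the amide; the chelated tetrahedral intermediate needs no bridged ring and resists a second addition, and acid work-up gives 19.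

Step 4. Facial discrimination at C5 (methyl against silylethenyl) or the anti/syn preference may be poor, and the β-iodo enal may isomerise or suffer addition–elimination. The fallback sets out from 5 and 6 and comes back at diol 12. MnO2 oxidation of 6 gives but-2-ynal F2, a slimmer and more robust electrophile. Addition of the lithium enolate 10 (from 5 and MeLi) to F2 at −78 °C gives the propargylic aldol (2S,3S)-2-[(1R)-1-hydroxybut-2-yn-1-yl]-3-methyl-3-[1-(trimethylsilyl)ethenyl]cyclopentan-1-one F3. Organocerium addition as in step 5 gives the alkynyl diol (1R,2S,3S)-2-[(1R)-1-hydroxybut-2-yn-1-yl]-3-methyl-1-(propan-2-yl)-3-[1-(trimethylsilyl)ethenyl]cyclopentan-1-ol F4. Hydroxyl-directed trans-hydroalumination with NaAlH2(OCH2CH2OMe)2 followed by I2 then installs the Z-iodoalkene late and gives 12.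

Step 7. The strained trans-fused lactol (axial alkenyl group 1,3 to the angular methyl) may form slowly, so that the aldehyde stalls or the allylic secondary alcohol is oxidised in its place. The fallback sets out from triol 14 and comes back at lactone 16. Oxidation of the primary alcohol to the acid with TEMPO (cat.), NaOCl (cat.) and NaClO2 (MeCN, pH 6.7 buffer), with loss of the α-silyl group on acidic work-up, gives the hydroxy acid 2-[(1R,2S,3R)-3-hydroxy-2-[(1R,2Z)-1-hydroxy-3-iodobut-2-en-1-yl]-1-methyl-3-(propan-2-yl)cyclopentyl]acetic acid F5. Yamaguchi lactonisation (2,4,6-trichlorobenzoyl chloride, Et3N, THF; then DMAP, toluene) closes the δ-lactone 16 by acyl activation in place of lactol oxidation.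

**Further compounds**

F1 | step 8 | 2-[(1R,2S,3R)-3-hydroxy-2-[(1R,2Z)-1-hydroxy-3-iodobut-2-en-1-yl]-1-methyl-3-(propan-2-yl)cyclopentyl]-N-methoxy-N-methylacetamide | C/C(I)=C/[C@H](O)[C@H]1[C@](O)(C(C)C)CC[C@]1(C)CC(=O)N(C)OC
F2 | step 4 | but-2-ynal | CC#CC=O
F3 | step 4 | (2S,3S)-2-[(1R)-1-hydroxybut-2-yn-1-yl]-3-methyl-3-[1-(trimethylsilyl)ethenyl]cyclopentan-1-one | CC#C[C@H](O)[C@H]1C(=O)CC[C@]1(C)C(=C)[Si](C)(C)C
F4 | step 4 | (1R,2S,3S)-2-[(1R)-1-hydroxybut-2-yn-1-yl]-3-methyl-1-(propan-2-yl)-3-[1-(trimethylsilyl)ethenyl]cyclopentan-1-ol | CC#C[C@H](O)[C@H]1[C@](O)(C(C)C)CC[C@]1(C)C(=C)[Si](C)(C)C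
F5 | step 7 | 2-[(1R,2S,3R)-3-hydroxy-2-[(1R,2Z)-1-hydroxy-3-iodobut-2-en-1-yl]-1-methyl-3-(propan-2-yl)cyclopentyl]acetic acid | C/C(I)=C/[C@H](O)[C@H]1[C@](O)(C(C)C)CC[C@]1(C)CC(=O)O
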